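Everything rests on viewing the benzofuran core as a contracted flavylium. In the target, furan atoms O1, C2 (bearing the 4-hydroxyphenyl group) and C3 sit on the phloroglucinol ring, and C3 carries the 2,4-dihydroxybenzoyl carbonyl carbon outside the ring; that exocyclic carbon is the former C3 of a 2,3-diarylchromenylium cation. Hydrogen peroxide converts the permethylated chromenylium salt, assembled from a salicylaldehyde and a deoxybenzoin, into the 3-aroyl-2-arylbenzofuran in a single operation by bonding old C2 to old C4 and oxidising old C3 to the ketone. The 2-arylpropenoyl arm on C7 follows by acylation, protecting-group exchange, methylenation and base-free deprotection.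

Key step: step 3

Remark on the chemistry: benzofuran atoms are numbered O1, C2, C3, C3a, C4 to C7, C7a and chromenylium atoms O1, C2, C3, C4, C4a, C5 to C8, C8a. MOM = methoxymethyl, TBS = tert-butyldimethylsilyl. Only the transient compounds 6, 7 and 13 contain stereocentres; they are assumed to form as racemates, and these centres disappear within the same step.

Step 1
Reactants: 1 4'-methoxyacetophenone; 2 1-bromo-2,4-dimethoxybenzene
Product: 3 2-(2,4-dimethoxyphenyl)-1-(4-methoxyphenyl)ethanone
Conditions: Pd2(dba)3 (1 mol %), Xantphos (2.5 mol %), NaOtBu (2.2 equiv), 1 (1.2 equiv), THF, 70 °C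
Reagents that add atoms: none
Why: Palladium-catalysed α-arylation of a ketone enolate, in which the aryl–palladium bromide from 2 couples with the sodium enolate of 1, and the ortho-methoxy group of 2 together with immediate deprotonation of the more acidic product should hold the reaction at monoarylation.

Step 2
Reactants: 3 2-(2,4-dimethoxyphenyl)-1-(4-methoxyphenyl)ethanone; 4 2-hydroxy-4,6-dimethoxybenzaldehyde
Product: 5 3-(2,4-dimethoxyphenyl)-5,7-dimethoxy-2-(4-methoxyphenyl)chromenylium chloride
Conditions: dry HCl (g), EtOAc–AcOH, 0 °C to 20 °C, 24–48 h; Et2O to precipitate the salt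
Reagents that add atoms: hydrogen chloride, Cl
Why: Acid-mediated crossed aldol condensation and cyclodehydration (the classical salicylaldehyde-plus-ketone flavylium synthesis), in which the enol of 3 attacks the protonated aldehyde of 4, the phenol closes onto the aryl ketone and the aromatic pyrylium cation is the thermodynamic sink, while aryl methyl ethers are inert to HCl at room temperature.

Step 3
Reactants: 5 3-(2,4-dimethoxyphenyl)-5,7-dimethoxy-2-(4-methoxyphenyl)chromenylium chloride
Product: 8 (2,4-dimethoxyphenyl)[4,6-dimethoxy-2-(4-methoxyphenyl)-1-benzofuran-3-yl]methanone, via epoxy hemiketal 6 (not isolated), via hydroxydihydrobenzofuran 7 (not isolated)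
Conditions: 30% aq H2O2 (4 equiv), NaOAc (1.2 equiv)/AcOH buffer (pH ca. 4–5), MeOH–H2O, 20 °C
Reagents that add atoms: hydrogen peroxide, OO
Why: H2O2 adds to the electrophilic C2 of the cation and one peroxide oxygen is then passed to the electron-rich C3=C4 bond of the resulting 2H-chromene, giving the 3,4-epoxide of the C2 hemiketal (6). The oxirane opens at C4, where the cation is benzylic to the 5,7-dimethoxy ring, and the doubly oxygenated C2 shifts from C3 to C4 while C3 collapses to the 2,4-dimethoxyphenyl ketone, giving hemiketal 7, which loses water under the weakly acidic conditions to aromatise the furan. The closest known reaction type is the peroxide oxidation of 3-substituted flavylium salts to 3-acyl-2-arylbenzofurans, a semipinacol (Meinwald-type) ring contraction related to the acyl shift of chalcone epoxides. The furan ring is closed not by cyclisation of a chain but by 1,2-shift ring contraction: the new C2–C4 bond (benzofuran C2–C3) forms as the old C2–C3 bond breaks, with O1–C2 and C4–C4a intact, so the aryl group stays on C2 and the aroyl group ends on C3. The stereocentres of 6 and 7 are transient and are erased by the dehydration, so nothing has to be controlled. The step needs migration of C2 to win over Baeyer–Villiger-type oxygen insertion at a C2 hydroperoxide and over shift of the 3-aryl group; this is favoured because C2 is a masked acyl carbon bearing two oxygens, C4 is stabilised by the phloroglucinol-type ring, C3 carries no hydrogen and the medium is buffered and only weakly acidic.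

Step 4
Reactants: 8 (2,4-dimethoxyphenyl)[4,6-dimethoxy-2-(4-methoxyphenyl)-1-benzofuran-3-yl]methanone; 9 4-methoxyphenylacetyl chloride
Product: 10 1-[3-(2,4-dimethoxybenzoyl)-4,6-dimethoxy-2-(4-methoxyphenyl)-1-benzofuran-7-yl]-2-(4-methoxyphenyl)ethanone
Conditions: SnCl4 (2.5 equiv), CH2Cl2, −20 °C to 0 °C
Reagents that add atoms: none
Why: Friedel–Crafts acylation, directed to the only ring with three oxygen donors and, within it, to C7 (between 6-OMe and O1), which is less hindered than C5 (between two methoxy groups, one buttressed by the peri aroyl group) and is the usual site of attack in 2,3-disubstituted 4,6-dimethoxybenzofurans; any methyl ether lost next to a carbonyl is harmless because step 5 removes them all.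

Step 5
Reactants: 10 1-[3-(2,4-dimethoxybenzoyl)-4,6-dimethoxy-2-(4-methoxyphenyl)-1-benzofuran-7-yl]-2-(4-methoxyphenyl)ethanone
Product: 11 1-[3-(2,4-dihydroxybenzoyl)-4,6-dihydroxy-2-(4-hydroxyphenyl)-1-benzofuran-7-yl]-2-(4-hydroxyphenyl)ethanone
Conditions: BBr3 (12 equiv), CH2Cl2, −78 °C to 20 °C; then MeOH, H2O
Reagents that add atoms: none
Why: Lewis-acid cleavage of aryl methyl ethers (BBr3 demethylation), in which each ether forms a boron–oxonium adduct that bromide dealkylates, the ethers ortho or peri to the two ketones going first through chelation, while the benzofuran, both ketones and the CH2 group are inert.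

Step 6
Reactants: 11 1-[3-(2,4-dihydroxybenzoyl)-4,6-dihydroxy-2-(4-hydroxyphenyl)-1-benzofuran-7-yl]-2-(4-hydroxyphenyl)ethanone
Product: 12 1-{3-[2,4-bis(methoxymethoxy)benzoyl]-4,6-bis(methoxymethoxy)-2-[4-(methoxymethoxy)phenyl]-1-benzofuran-7-yl}-2-[4-(methoxymethoxy)phenyl]ethanone
Conditions: NaH (6.6 equiv), MOMCl (7 equiv), DMF, 0 °C to 20 °C
Reagents that add atoms: chloromethyl methyl ether, COCCl
Why: Williamson-type O-alkylation of the six phenoxides by the reactive α-chloro ether, with NaH kept just above six equivalents so that the far less acidic ketone CH2 is not deprotonated; this masks every phenol, above all 6-OH, before the enone exists.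

Step 7
Reactants: 12 1-{3-[2,4-bis(methoxymethoxy)benzoyl]-4,6-bis(methoxymethoxy)-2-[4-(methoxymethoxy)phenyl]-1-benzofuran-7-yl}-2-[4-(methoxymethoxy)phenyl]ethanone
Product: 14 1-{3-[2,4-bis(methoxymethoxy)benzoyl]-4,6-bis(methoxymethoxy)-2-[4-(methoxymethoxy)phenyl]-1-benzofuran-7-yl}-2-[4-(methoxymethoxy)phenyl]prop-2-en-1-one, via Mannich base 13 (not isolated)
Conditions: CH2(NMe2)2 (4 equiv), Ac2O (4 equiv), THF, 65 °C
Reagents that add atoms: bis(dimethylamino)methane, CN(C)CN(C)C
Why: Mannich reaction followed by E1cB β-elimination (one-pot α-methylenation by the iminium acetate formed from the aminal and Ac2O), which can occur only at the C7 arylacetyl ketone because the 3-aroyl ketone has no α-hydrogen, the Mannich base 13 losing dimethylamine on warming to give the terminal C=CH2 with no stereochemical issue.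

Step 8
Reactants: 14 1-{3-[2,4-bis(methoxymethoxy)benzoyl]-4,6-bis(methoxymethoxy)-2-[4-(methoxymethoxy)phenyl]-1-benzofuran-7-yl}-2-[4-(methoxymethoxy)phenyl]prop-2-en-1-one
Product: 15 1-[3-(2,4-dihydroxybenzoyl)-4,6-dihydroxy-2-(4-hydroxyphenyl)-1-benzofuran-7-yl]-2-(4-hydroxyphenyl)prop-2-en-1-one (target CNP0181958.0)
Conditions: HCl (1.25 M in MeOH), CH2Cl2, 0 °C to 20 °C; dilution with water, extraction, no base wash; Sephadex LH-20 (MeOH)
Reagents that add atoms: none
Why: Acid-catalysed acetal solvolysis (transacetalisation to dimethoxymethane), which should cleave the six aryl MOM ethers at or below room temperature while methanol captures the CH2 unit, and since no phenoxide is formed at any point the 6-OH, hydrogen-bonded to the C7 carbonyl, should not add to the methylene carbon.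

Compound list
1 | 4'-methoxyacetophenone | CC(=O)c1ccc(OC)cc1 | starting material
2 | 1-bromo-2,4-dimethoxybenzene | COc1ccc(Br)c(OC)c1 | starting material
3 | 2-(2,4-dimethoxyphenyl)-1-(4-methoxyphenyl)ethanone | COc1ccc(C(=O)Cc2ccc(OC)cc2OC)cc1 | intermediate
4 | 2-hydroxy-4,6-dimethoxybenzaldehyde | COc1cc(O)c(C=O)c(OC)c1 | starting material
5 | 3-(2,4-dimethoxyphenyl)-5,7-dimethoxy-2-(4-methoxyphenyl)chromenylium chloride | COc1ccc(-c2[o+]c3cc(OC)cc(OC)c3cc2-c2ccc(OC)cc2OC)cc1.[Cl-] | intermediate
6 | 3-(2,4-dimethoxyphenyl)-3,4-epoxy-5,7-dimethoxy-2-(4-methoxyphenyl)chroman-2-ol (epoxy hemiketal; racemic, relative configuration open) | COc1ccc(C2(O)Oc3cc(OC)cc(OC)c3C3OC32c2ccc(OC)cc2OC)cc1 | intermediate (not isolated)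
7 | (2,4-dimethoxyphenyl)[2-hydroxy-4,6-dimethoxy-2-(4-methoxyphenyl)-2,3-dihydro-1-benzofuran-3-yl]methanone (racemic, relative configuration open) | COc1ccc(C2(O)Oc3cc(OC)cc(OC)c3C2C(=O)c2ccc(OC)cc2OC)cc1 | intermediate (not isolated)
8 | (2,4-dimethoxyphenyl)[4,6-dimethoxy-2-(4-methoxyphenyl)-1-benzofuran-3-yl]methanone | COc1ccc(-c2oc3cc(OC)cc(OC)c3c2C(=O)c2ccc(OC)cc2OC)cc1 | intermediate
9 | 4-methoxyphenylacetyl chloride | COc1ccc(CC(=O)Cl)cc1 | starting material
10 | 1-[3-(2,4-dimethoxybenzoyl)-4,6-dimethoxy-2-(4-methoxyphenyl)-1-benzofuran-7-yl]-2-(4-methoxyphenyl)ethanone | COc1ccc(CC(=O)c2c(OC)cc(OC)c3c(C(=O)c4ccc(OC)cc4OC)c(-c4ccc(OC)cc4)oc23)cc1 | intermediate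
11 | 1-[3-(2,4-dihydroxybenzoyl)-4,6-dihydroxy-2-(4-hydroxyphenyl)-1-benzofuran-7-yl]-2-(4-hydroxyphenyl)ethanone | O=C(Cc1ccc(O)cc1)c1c(O)cc(O)c2c(C(=O)c3ccc(O)cc3O)c(-c3ccc(O)cc3)oc12 | intermediate
12 | 1-{3-[2,4-bis(methoxymethoxy)benzoyl]-4,6-bis(methoxymethoxy)-2-[4-(methoxymethoxy)phenyl]-1-benzofuran-7-yl}-2-[4-(methoxymethoxy)phenyl]ethanone | COCOc1ccc(CC(=O)c2c(OCOC)cc(OCOC)c3c(C(=O)c4ccc(OCOC)cc4OCOC)c(-c4ccc(OCOC)cc4)oc23)cc1 | intermediate
13 | 1-{3-[2,4-bis(methoxymethoxy)benzoyl]-4,6-bis(methoxymethoxy)-2-[4-(methoxymethoxy)phenyl]-1-benzofuran-7-yl}-3-(dimethylamino)-2-[4-(methoxymethoxy)phenyl]propan-1-one (Mannich base, racemic) | COCOc1ccc(C(CN(C)C)C(=O)c2c(OCOC)cc(OCOC)c3c(C(=O)c4ccc(OCOC)cc4OCOC)c(-c4ccc(OCOC)cc4)oc23)cc1 | intermediate (not isolated)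
14 | 1-{3-[2,4-bis(methoxymethoxy)benzoyl]-4,6-bis(methoxymethoxy)-2-[4-(methoxymethoxy)phenyl]-1-benzofuran-7-yl}-2-[4-(methoxymethoxy)phenyl]prop-2-en-1-one | C=C(C(=O)c1c(OCOC)cc(OCOC)c2c(C(=O)c3ccc(OCOC)cc3OCOC)c(-c3ccc(OCOC)cc3)oc12)c1ccc(OCOC)cc1 | intermediate
15 | 1-[3-(2,4-dihydroxybenzoyl)-4,6-dihydroxy-2-(4-hydroxyphenyl)-1-benzofuran-7-yl]-2-(4-hydroxyphenyl)prop-2-en-1-one | C=C(C(=O)c1c(O)cc(O)c2c(C(=O)c3ccc(O)cc3O)c(-c3ccc(O)cc3)oc12)c1ccc(O)cc1 | target

Total step count: 8
Longest linear sequence: 8 steps (1 or 2 to 15)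

Steps most likely to fail

Step 3. After peroxide addition at C2, oxygen insertion into the C2–C3 bond with ring opening to an aryl ester may outrun oxygen transfer to C3=C4. The 3-aryl group may migrate instead of C2. If the hemiketal opens before the shift, the phenol may re-close on either carbonyl and blur the C2/C3 assignment. Fallback, setting out from 4 and returning at 8: Bestmann–Ohira homologation of 4 (dimethyl (1-diazo-2-oxopropyl)phosphonate, K2CO3, MeOH, 20 °C) should give 2-ethynyl-3,5-dimethoxyphenol F1. Sonogashira coupling of F1 with 4-iodoanisole (PdCl2(PPh3)2, CuI, Et3N, THF, 20 °C) should give 3,5-dimethoxy-2-[(4-methoxyphenyl)ethynyl]phenol F2. Carbonylative heteroannulation of F2 with 1-iodo-2,4-dimethoxybenzene under CO (1 atm, Pd(PPh3)4, K2CO3, MeCN, 45 °C) closes the furan by 5-endo-dig attack of the phenoxide on the alkyne activated by the aroylpalladium species and, after reductive elimination, delivers 8 with the aryl group fixed on C2 and the aroyl group on C3.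

Step 4. The acylium ion may attack C5 or the dimethoxybenzoyl ring instead of C7, the Lewis acid may strip methyl ethers next to carbonyls, and the arylacetyl chloride may be lost through ketene formation or self-acylation. Fallback, setting out from 8 and returning at 10: Vilsmeier–Haack formylation (POCl3, DMF, 0 °C to 60 °C; aq NaOAc) uses a small electrophile without a metal Lewis acid and should give 3-(2,4-dimethoxybenzoyl)-4,6-dimethoxy-2-(4-methoxyphenyl)-1-benzofuran-7-carbaldehyde F3, on which the site of substitution could be verified before the side chain is invested. Addition of 4-methoxybenzylmagnesium chloride (THF, −78 °C), chemoselective for the aldehyde over the hindered diaryl ketone, should give racemic (2,4-dimethoxyphenyl){7-[1-hydroxy-2-(4-methoxyphenyl)ethyl]-4,6-dimethoxy-2-(4-methoxyphenyl)-1-benzofuran-3-yl}methanone F4. Dess–Martin oxidation of F4 (CH2Cl2, 20 °C) then leads to 10.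

Step 8. Acid may catalyse conjugate addition of methanol to the 2-arylpropenone or ring closure of the freed 6-OH onto the methylene carbon (isoflavanone formation), and cleavage of six acetals may stall before completion. Fallback, setting out from 11 and returning at 15: silylation (TBSCl, imidazole, DMAP cat., DMF, 40 °C) should give 1-{3-[2,4-bis(tert-butyldimethylsilyloxy)benzoyl]-4,6-bis(tert-butyldimethylsilyloxy)-2-[4-(tert-butyldimethylsilyloxy)phenyl]-1-benzofuran-7-yl}-2-[4-(tert-butyldimethylsilyloxy)phenyl]ethanone F5. Amine-salt-mediated methylenation of F5 (paraformaldehyde, diisopropylammonium trifluoroacetate, THF, reflux) should give the corresponding prop-2-en-1-one, hexakis(TBS) ether F6. Desilylation of F6 with HF·pyridine (THF, 0 °C, plastic vessel, no base in the work-up) releases 15 through silicon–fluorine bond formation in an acidic medium, with no alcohol solvent and no acetal-derived electrophile present.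

Further compounds
F1 | step 3 | 2-ethynyl-3,5-dimethoxyphenol | C#Cc1c(O)cc(OC)cc1OC
F2 | step 3 | 3,5-dimethoxy-2-[(4-methoxyphenyl)ethynyl]phenol | COc1ccc(C#Cc2c(O)cc(OC)cc2OC)cc1
F3 | step 4 | 3-(2,4-dimethoxybenzoyl)-4,6-dimethoxy-2-(4-methoxyphenyl)-1-benzofuran-7-carbaldehyde | COc1ccc(-c2oc3c(C=O)c(OC)cc(OC)c3c2C(=O)c2ccc(OC)cc2OC)cc1
F4 | step 4 | (2,4-dimethoxyphenyl){7-[1-hydroxy-2-(4-methoxyphenyl)ethyl]-4,6-dimethoxy-2-(4-methoxyphenyl)-1-benzofuran-3-yl}methanone (racemic) | COc1ccc(CC(O)c2c(OC)cc(OC)c3c(C(=O)c4ccc(OC)cc4OC)c(-c4ccc(OC)cc4)oc23)cc1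
F5 | step 8 | 1-{3-[2,4-bis(tert-butyldimethylsilyloxy)benzoyl]-4,6-bis(tert-butyldimethylsilyloxy)-2-[4-(tert-butyldimethylsilyloxy)phenyl]-1-benzofuran-7-yl}-2-[4-(tert-butyldimethylsilyloxy)phenyl]ethanone | CC(C)(C)[Si](C)(C)Oc1ccc(CC(=O)c2c(O[Si](C)(C)C(C)(C)C)cc(O[Si](C)(C)C(C)(C)C)c3c(C(=O)c4ccc(O[Si](C)(C)C(C)(C)C)cc4O[Si](C)(C)C(C)(C)C)c(-c4ccc(O[Si](C)(C)C(C)(C)C)cc4)oc23)cc1
F6 | step 8 | 1-{3-[2,4-bis(tert-butyldimethylsilyloxy)benzoyl]-4,6-bis(tert-butyldimethylsilyloxy)-2-[4-(tert-butyldimethylsilyloxy)phenyl]-1-benzofuran-7-yl}-2-[4-(tert-butyldimethylsilyloxy)phenyl]prop-2-en-1-one | C=C(C(=O)c1c(O[Si](C)(C)C(C)(C)C)cc(O[Si](C)(C)C(C)(C)C)c2c(C(=O)c3ccc(O[Si](C)(C)C(C)(C)C)cc3O[Si](C)(C)C(C)(C)C)c(-c3ccc(O[Si](C)(C)C(C)(C)C)cc3)oc12)c1ccc(O[Si](C)(C)C(C)(C)C)cc1
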